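Readings and results come from a simulation on assumed constants.

**Two runs.** The north-east run has 4.06 times the [catalyst] of the south-east run, and the new flask has a [catalyst] between them.

| setting | south-east | north-east | flask |
|---|---|---|---|
| left-handed substrate | 24 mM | 24 mM | 24 mM |
| right-handed substrate | 24 mM | 24 mM | 24 mM |
| reagent | 60 mM | 60 mM | 60.0 mM |
| catalyst | 32 µM | 130 µM | 65 µM |
| remark | run made earlier | run made earlier |  |
| time |  |  | 20 min |

| run | time / min | left-handed product / % | right-handed product / % |
|---|---|---|---|
| south-east | 1.00 | 7 | 3 |
| south-east | 1.33 | 9 | 5 |
| south-east | 2.00 | 10 | 11 |
| south-east | 3.00 | 12 | 7 |
| south-east | 5.00 | 20 | 12 |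
| south-east | 8.00 | 23 | 16 |
| south-east | 12.0 | 31 | 15 |
| north-east | 1.50 | 25 | 16 |
| north-east | 3.00 | 34 | 22 |
| north-east | 5.00 | 40 | 25 |
| north-east | 6.00 | 41 | 31 |
| north-east | 8.00 | 44 | 32 |
| north-east | 10.0 | 50 | 31 |
| north-east | 12.0 | 47 | 29 |

(scatter of a reading: 1.5 percentage points)

- catalyst is single-handed; left-handed substrate and right-handed substrate are mirror images of each other, charged as a racemate, each of them at the stated concentration
- the numbers in the tables scatter with a standard deviation of 1.5 percentage points
- candidate steps: reagent <-> dormant form; left-handed substrate <-> right-handed substrate; reagent + catalyst + left-handed substrate -> catalyst + left-handed product; reagent + catalyst + right-handed substrate -> catalyst + right-handed product; 2 reagent -> homo dimer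
- an excess is the difference of the two amounts in percent of their sum
- an excess is below zero if the other one leads

* left-handed product and right-handed product together, in percent of the left-handed substrate and right-handed substrate charged together, at 20 min
* excess of left-handed product over right-handed product in the product at 20 min
* whether the exchange between left-handed substrate and right-handed substrate keeps pace with the reaction: how far the product's excess at 20 min gets from its value without exchange to its value with instant exchange (above 80% keeps pace, below 20% hardly takes part, else lags behind)

**Steady excess.** Each substrate makes its own product. Left-handed product adds up to 112% over the south-east readings and right-handed product to 69.0%, a read ratio of 1.62, which I take as the selectivity factor. If exchange holds the two substrates equal, every turn picks left and right in that ratio, so the product keeps one excess at any yield: the steady excess, read as 23.8%.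

**Left-handed balance.** In the north-east run, without exchange, left-handed product can reach at most 50.0% of the two substrates together, since left-handed substrate is that share of the charge. The last north-east readings average 47.0% left-handed product. Separate pools would then hold 6.00% of the left-handed charge. What remains of the right-handed charge is that share raised to the power 1/ratio, which gives 41.2% right-handed product. The same readings average 30.7%, a gap of 11 percentage points against a scatter of 1.5 points. So I expect exchange to keep pace and the flask's excess to be 23.8%; I reckon no yield of my own.

**The forecast.** The forecast gives a yield of 67%, an excess of 22% and, for the exchange, hardly takes part, saying “That fits little or no exchange; instant exchange would hold about 35.” We part on the pace, and on the excess by 1.8 points.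

    reagent ⇌ dormant form (K = 0.427, k = 0.00328 s⁻¹)
    left-handed substrate ⇌ right-handed substrate (k = 0.0140 s⁻¹)
    reagent + catalyst + left-handed substrate → catalyst + left-handed product (k = 1530 M⁻² s⁻¹)
    reagent + catalyst + right-handed substrate → catalyst + right-handed product (k = 945 M⁻² s⁻¹)
    2 reagent → homo dimer (k = 0.0251 M⁻¹ s⁻¹)

**Result, neighbour.** The flask gives a yield of 72.8%, an excess of 22.3% and, for the exchange, keeps pace, so the forecast's yield is 5.8 points short. Without exchange the excess at 20.0 min is 11.8%, and the flask gets 89% of the way to its instant-exchange value. The steady excess stands 1.5 points above the flask's figure. The neighbour with 0.016 mM of catalyst, about a quarter of this flask's, reaches a lower yield, 36.6%. The same reckoning again says 23.8%, and the neighbour gives an excess of 23.3%, with left-handed product at 22.6% and right-handed product at 14.0%, a ratio of 1.61.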